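The target is epicatechin-(4β→6)-epicatechin-(4β→8)-epicatechin-(4β→6)-epicatechin (units U1–U4), so all eight C2/C3 stereocentres are bought with (−)-epicatechin. Everything rests on cutting C4 (ring C) of U3 from C6 (ring A) of U4. The key step ionises a 4-alkoxy group on U3 of a perbenzylated trimer. The cation, stabilised by O5, O7 and O1 of its phloroglucinol ring A, alkylates an 8-bromo-epicatechin ether. One operation completes the carbon skeleton, sets C4 β (anti to the α C2-aryl and C3-oxygen) and enforces C6 regiochemistry, because bromine occupies the intrinsically preferred C8. The trimer arises by orthogonal O/S leaving-group activation; bromines and benzyls leave together.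

Key step: step 8

Remark: flavan numbering is used (ring A = phloroglucinol ring, ring B = catechol ring, ring C = pyran ring). U1 is the top unit and U4 the bottom unit with the C4 methylene. α is the face that carries the C2 aryl and the C3 oxygen, and β is the opposite face. Bn = benzyl, Xy = 2,6-dimethylphenyl.

Step 1
Reactants: 1 (−)-epicatechin
Product: 2 3,5,7,3',4'-penta-O-benzyl-(−)-epicatechin (2R,3R)
Conditions: BnBr (6 equiv), NaH (6 equiv, added last), DMF, −20 °C to rt
Reagents that add atoms: benzyl bromide, BrCc1ccccc1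
Why: Williamson ether synthesis at the four phenols and the C3 alcohol; because NaH is added to the cold mixture that already holds BnBr, each oxyanion should be trapped as it forms, so base-induced opening of ring C (the path that epimerises C2) should not compete and both stereocentres are carried over unchanged.

Step 2
Reactants: 2 penta-O-benzyl-(−)-epicatechin
Product: 3 8-bromo-penta-O-benzyl-(−)-epicatechin (U4 building block)
Conditions: NBS (1.0 equiv), CH2Cl2, −78 °C to 0 °C
Reagents that add atoms: N-bromosuccinimide, O=C1CCC(=O)N1Br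
Why: Electrophilic aromatic bromination: in benzylated flavan-3-ols C8 is the most nucleophilic CH of ring A, so one equivalent of NBS at low temperature should stop at the 8-bromide, which serves both as U4 building block and as precursor of U1 and U2.

Step 3
Reactants: 3 8-bromo-penta-O-benzyl-(−)-epicatechin
Product: 4 8-bromo-4β-(2-ethoxyethoxy)-penta-O-benzylepicatechin (2,3-cis-3,4-trans; U1 building block)
Conditions: DDQ (1.5 equiv), 2-ethoxyethanol (5 equiv), CH2Cl2, rt
Reagents that add atoms: 2-ethoxyethanol, CCOCCO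
Why: DDQ benzylic oxidation: hydride abstraction from C4 gives the ring-A-stabilised flavan-4-yl cation, which the alcohol traps from the β face, anti to the α-oriented C2 aryl and C3 benzyloxy groups (the 4β centre formed here only carries a leaving group).

Step 4
Reactants: 4 8-bromo-4β-(2-ethoxyethoxy)-penta-O-benzylepicatechin
Product: 5 8-bromo-4β-(2,6-dimethylphenylthio)-penta-O-benzylepicatechin (2,3-cis-3,4-trans; U2 building block)
Conditions: XySH (1.5 equiv), BF3·OEt2 (0.3 equiv), CH2Cl2, −78 °C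
Reagents that add atoms: 2,6-dimethylbenzenethiol, Cc1cccc(C)c1S
Why: Lewis acid mediated SN1 exchange of the C4 ether for a thiol (the chemistry of proanthocyanidin thiolysis), again from the β face; the soft thiol outruns C6 of a second molecule, and the two ortho methyl groups are chosen to block later sulfur transfer between units.

Step 5
Reactants: 2 penta-O-benzyl-(−)-epicatechin
Product: 6 4β-(2-ethoxyethoxy)-penta-O-benzylepicatechin (2,3-cis-3,4-trans; U3 building block)
Conditions: DDQ (1.5 equiv), 2-ethoxyethanol (5 equiv), CH2Cl2, 0 °C to rt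
Reagents that add atoms: 2-ethoxyethanol, CCOCCO
Why: Same DDQ benzylic oxidation as in step 3, here on the more electron-rich bromine-free ring A, with β-face trapping by the alcohol; C8–H stays free as the nucleophilic site of U3.

Step 6
Reactants: 4 8-bromo-4β-(2-ethoxyethoxy)-penta-O-benzylepicatechin; 5 8-bromo-4β-(2,6-dimethylphenylthio)-penta-O-benzylepicatechin
Product: 7 U1–U2 dimer, [8-bromo-penta-O-benzylepicatechin]-(4β→6)-[8-bromo-4β-(2,6-dimethylphenylthio)-penta-O-benzylepicatechin]
Conditions: 5 (2 equiv), BF3·OEt2 (0.5 equiv), 4 Å MS, CH2Cl2, −78 to −30 °C, slow addition of 4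
Reagents that add atoms: none
Why: Friedel–Crafts-type interflavan coupling under orthogonal activation: the hard Lewis acid ionises only the C4–O group of 4 while the C4–S group of 5 stays, bromine on C8 of 5 leaves C6 as its only ring A CH, β-face attack anti to the C2 aryl and C3 benzyloxy groups sets C4 of U1, and slow addition of 4 to excess 5 holds back self-condensation.

Step 7
Reactants: 7 U1–U2 dimer thioether; 6 4β-(2-ethoxyethoxy)-penta-O-benzylepicatechin
Product: 8 U1–U2–U3 trimer, [8-bromo-penta-O-benzylepicatechin]-(4β→6)-[8-bromo-penta-O-benzylepicatechin]-(4β→8)-[4β-(2-ethoxyethoxy)-penta-O-benzylepicatechin]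
Conditions: 6 (1.5 equiv), NIS (1.1 equiv), 4 Å MS, CH2Cl2, −78 to −20 °C
Reagents that add atoms: none
Why: Iodonium activation of the aryl thioether (thioglycoside-type soft activation) releases the U2 flavan-4-yl cation under neutral conditions, since succinimide takes up the proton, so the C4–O group of 6 and 8 should persist; the free and intrinsically most nucleophilic C8 of 6 attacks from the β face and sets C4 of U2.

Step 8
Reactants: 8 U1–U2–U3 trimer with the 4β-(2-ethoxyethoxy) group on U3; 3 8-bromo-penta-O-benzyl-(−)-epicatechin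
Product: 9 protected tetramer, [8-bromo-penta-O-benzylepicatechin]-(4β→6)-[8-bromo-penta-O-benzylepicatechin]-(4β→8)-[penta-O-benzylepicatechin]-(4β→6)-[8-bromo-penta-O-benzylepicatechin] (icosa-O-benzyl tribromide)
Conditions: 3 (4 equiv), BF3·OEt2 (0.5 equiv), 4 Å MS, CH2Cl2, −78 to −30 °C, syringe-pump addition of 8
Reagents that add atoms: none
Why: BF3 binds the chelating 2-ethoxyethoxy group at C4 of U3, its departure gives a flavan-4-yl cation that is in effect a quinone-methide-type oxocarbenium ion of ring A stabilised by O5, O7 and O1, and C6 of 3 attacks it before loss of H6 restores aromaticity (SN1-type Friedel–Crafts alkylation). The closest known reaction type is the Lewis acid mediated interflavan coupling of C4-oxygenated flavan-3-ol ethers with C8-halogen-capped flavan nucleophiles. No ring is closed. The one new stereocentre, C4 of U3, is under substrate control: the half-chair cation carries its C2 aryl and C3 benzyloxy groups on the α face, so the arene should add from the β face to give the 3,4-trans (4β) bond. Regioselectivity for C6 over C8 of U4 is secured by the bromine on C8 of 3, which leaves C6–H as the only ring A position, and O-alkylation is excluded because O3 is benzylated. Chemoselectivity against self-condensation through the C6–H of U1 and U3 is sought by adding 8 slowly to excess 3, so that each molecule is ionised amid a surplus of the small nucleophile, and the low temperature should spare the two interflavan bonds already present.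

Step 9
Reactants: 9 protected tetramer
Product: 10 epicatechin-(4β→6)-epicatechin-(4β→8)-epicatechin-(4β→6)-epicatechin (CNP0120618.1)
Conditions: H2 (1 atm), Pd(OH)2/C, Et3N (3 equiv), THF/MeOH/H2O, rt
Reagents that add atoms: none
Why: Heterogeneous catalytic hydrogenolysis cleaves all twenty benzyl ethers and hydrodebrominates the three aryl bromides in one operation, while Et3N takes up the HBr so that the acid-labile interflavan bonds and all eleven stereocentres should stay untouched.

Compound list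

1 | (−)-epicatechin | Oc1cc(O)c2c(c1)O[C@H](c1ccc(O)c(O)c1)[C@H](O)C2 | starting material
2 | 3,5,7,3',4'-penta-O-benzyl-(−)-epicatechin | c4ccccc4COc1cc(OCc4ccccc4)c2c(c1)O[C@H](c5ccc(OCc4ccccc4)c(OCc4ccccc4)c5)[C@H](OCc4ccccc4)C2 | intermediate
3 | 8-bromo-penta-O-benzyl-(−)-epicatechin | c4ccccc4COc1cc(OCc4ccccc4)c2c(c1Br)O[C@H](c5ccc(OCc4ccccc4)c(OCc4ccccc4)c5)[C@H](OCc4ccccc4)C2 | intermediate
4 | 8-bromo-4β-(2-ethoxyethoxy)-penta-O-benzylepicatechin | c4ccccc4COc1cc(OCc4ccccc4)c2c(c1Br)O[C@H](c5ccc(OCc4ccccc4)c(OCc4ccccc4)c5)[C@H](OCc4ccccc4)[C@H]2OCCOCC | intermediate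
5 | 8-bromo-4β-(2,6-dimethylphenylthio)-penta-O-benzylepicatechin | c4ccccc4COc1cc(OCc4ccccc4)c2c(c1Br)O[C@H](c5ccc(OCc4ccccc4)c(OCc4ccccc4)c5)[C@H](OCc4ccccc4)[C@H]2Sc6c(C)cccc6C | intermediate
6 | 4β-(2-ethoxyethoxy)-penta-O-benzylepicatechin | c4ccccc4COc1cc(OCc4ccccc4)c2c(c1)O[C@H](c5ccc(OCc4ccccc4)c(OCc4ccccc4)c5)[C@H](OCc4ccccc4)[C@H]2OCCOCC | intermediate
7 | U1–U2 dimer thioether (4β→6) | c4ccccc4COc1cc(OCc4ccccc4)c2c(c1Br)O[C@H](c5ccc(OCc4ccccc4)c(OCc4ccccc4)c5)[C@H](OCc4ccccc4)[C@H]2c1c(OCc4ccccc4)c(Br)c2c(c1OCc4ccccc4)[C@H](Sc6c(C)cccc6C)[C@@H](OCc4ccccc4)[C@@H](c5ccc(OCc4ccccc4)c(OCc4ccccc4)c5)O2 | intermediate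
8 | U1–U2–U3 trimer 4β-(2-ethoxyethyl) ether (4β→6, 4β→8) | c4ccccc4COc1cc(OCc4ccccc4)c2c(c1Br)O[C@H](c5ccc(OCc4ccccc4)c(OCc4ccccc4)c5)[C@H](OCc4ccccc4)[C@H]2c1c(OCc4ccccc4)c(Br)c2c(c1OCc4ccccc4)[C@H](c1c(OCc4ccccc4)cc(OCc4ccccc4)c3c1O[C@H](c5ccc(OCc4ccccc4)c(OCc4ccccc4)c5)[C@H](OCc4ccccc4)[C@H]3OCCOCC)[C@@H](OCc4ccccc4)[C@@H](c5ccc(OCc4ccccc4)c(OCc4ccccc4)c5)O2 | intermediate
9 | protected tetramer (icosa-O-benzyl tribromide; 4β→6, 4β→8, 4β→6) | c4ccccc4COc1cc(OCc4ccccc4)c2c(c1Br)O[C@H](c5ccc(OCc4ccccc4)c(OCc4ccccc4)c5)[C@H](OCc4ccccc4)[C@H]2c1c(OCc4ccccc4)c(Br)c2c(c1OCc4ccccc4)[C@H](c1c(OCc4ccccc4)cc(OCc4ccccc4)c3c1O[C@H](c5ccc(OCc4ccccc4)c(OCc4ccccc4)c5)[C@H](OCc4ccccc4)[C@H]3c1c(OCc4ccccc4)c(Br)c3c(c1OCc4ccccc4)C[C@@H](OCc4ccccc4)[C@@H](c5ccc(OCc4ccccc4)c(OCc4ccccc4)c5)O3)[C@@H](OCc4ccccc4)[C@@H](c5ccc(OCc4ccccc4)c(OCc4ccccc4)c5)O2 | intermediate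
10 | epicatechin-(4β→6)-epicatechin-(4β→8)-epicatechin-(4β→6)-epicatechin (CNP0120618.1) | Oc1cc(O)c2c(c1)O[C@H](c1ccc(O)c(O)c1)[C@H](O)[C@H]2c1c(O)cc2c(c1O)[C@H](c1c(O)cc(O)c3c1O[C@H](c1ccc(O)c(O)c1)[C@H](O)[C@H]3c1c(O)cc3c(c1O)C[C@@H](O)[C@@H](c1ccc(O)c(O)c1)O3)[C@@H](O)[C@@H](c1ccc(O)c(O)c1)O2 | target

Total step count: 9. Longest linear sequence: 8 steps (steps 1, 2, 3, 4, 6, 7, 8, 9).

Steps most likely to fail

Step 8. C6 of 3 is deactivated by bromine and flanked by two benzyloxy groups, so its attack may be slow. The ionised trimer could then be captured by the free C6–H positions of U1 and U3 in other trimer or product molecules, which means self-condensation and chain growth. The fallback removes these competitors structurally and sets out from 8. NBS (2 equiv, CH2Cl2, −78 °C to 0 °C) should brominate the two remaining ring A CH positions, C6 of U1 and C6 of U3, to give the fully capped tetrabromo trimer F1. This trimer has no nucleophilic ring A position left, so it can be coupled with a near-equimolar amount of 3 (BF3·OEt2, CH2Cl2, low temperature) to give the pentabromo tetramer F2. Hydrogenolysis as in step 9, with five equivalents of Et3N, comes back to the route at 10.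

Step 6. The C6–H of electrophile 4 is about as nucleophilic as that of 5, so self-condensation of 4 may compete, and the thio group may be exchanged between units. The fallback installs the leaving group only after the bond is made and sets out from 4 and 3. Compound 4 is coupled (BF3·OEt2, CH2Cl2, low temperature) with a large excess of the cheap, recoverable 3 to give the dibromo dimer with a C4 methylene on U2, F3. DDQ with 2-ethoxyethanol should then oxidise this only remaining C4 methylene to give the dimer 4β-(2-ethoxyethyl) ether F4. Thiol exchange as in step 4 (XySH, BF3·OEt2) comes back to the route at 7.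

Step 7. Orthogonality may be lost, with premature ionisation of the C4–O group of 6 or of 8 during the sulfur activation, followed by uncontrolled chain growth. The fallback uses a nucleophile without any leaving group and sets out from 7 and 2. The same iodonium activation of 7 in the presence of 2 should give the trimer with a C4 methylene on U3, F5. Late-stage DDQ oxidation with 2-ethoxyethanol at this single C4 methylene comes back to the route at 8.

Further compounds

F1 | step 8 | fully capped tetrabromo trimer (additional Br at C6 of U1 and C6 of U3) | c4ccccc4COc1c(Br)c(OCc4ccccc4)c2c(c1Br)O[C@H](c5ccc(OCc4ccccc4)c(OCc4ccccc4)c5)[C@H](OCc4ccccc4)[C@H]2c1c(OCc4ccccc4)c(Br)c2c(c1OCc4ccccc4)[C@H](c1c(OCc4ccccc4)c(Br)c(OCc4ccccc4)c3c1O[C@H](c5ccc(OCc4ccccc4)c(OCc4ccccc4)c5)[C@H](OCc4ccccc4)[C@H]3OCCOCC)[C@@H](OCc4ccccc4)[C@@H](c5ccc(OCc4ccccc4)c(OCc4ccccc4)c5)O2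
F2 | step 8 | pentabromo tetramer (icosa-O-benzyl) | c4ccccc4COc1c(Br)c(OCc4ccccc4)c2c(c1Br)O[C@H](c5ccc(OCc4ccccc4)c(OCc4ccccc4)c5)[C@H](OCc4ccccc4)[C@H]2c1c(OCc4ccccc4)c(Br)c2c(c1OCc4ccccc4)[C@H](c1c(OCc4ccccc4)c(Br)c(OCc4ccccc4)c3c1O[C@H](c5ccc(OCc4ccccc4)c(OCc4ccccc4)c5)[C@H](OCc4ccccc4)[C@H]3c1c(OCc4ccccc4)c(Br)c3c(c1OCc4ccccc4)C[C@@H](OCc4ccccc4)[C@@H](c5ccc(OCc4ccccc4)c(OCc4ccccc4)c5)O3)[C@@H](OCc4ccccc4)[C@@H](c5ccc(OCc4ccccc4)c(OCc4ccccc4)c5)O2
F3 | step 6 | dibromo dimer with C4 methylene on U2 (4β→6) | c4ccccc4COc1cc(OCc4ccccc4)c2c(c1Br)O[C@H](c5ccc(OCc4ccccc4)c(OCc4ccccc4)c5)[C@H](OCc4ccccc4)[C@H]2c1c(OCc4ccccc4)c(Br)c2c(c1OCc4ccccc4)C[C@@H](OCc4ccccc4)[C@@H](c5ccc(OCc4ccccc4)c(OCc4ccccc4)c5)O2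
F4 | step 6 | dimer 4β-(2-ethoxyethyl) ether on U2 | c4ccccc4COc1cc(OCc4ccccc4)c2c(c1Br)O[C@H](c5ccc(OCc4ccccc4)c(OCc4ccccc4)c5)[C@H](OCc4ccccc4)[C@H]2c1c(OCc4ccccc4)c(Br)c2c(c1OCc4ccccc4)[C@H](OCCOCC)[C@@H](OCc4ccccc4)[C@@H](c5ccc(OCc4ccccc4)c(OCc4ccccc4)c5)O2
F5 | step 7 | trimer with C4 methylene on U3 (4β→6, 4β→8) | c4ccccc4COc1cc(OCc4ccccc4)c2c(c1Br)O[C@H](c5ccc(OCc4ccccc4)c(OCc4ccccc4)c5)[C@H](OCc4ccccc4)[C@H]2c1c(OCc4ccccc4)c(Br)c2c(c1OCc4ccccc4)[C@H](c1c(OCc4ccccc4)cc(OCc4ccccc4)c3c1O[C@H](c5ccc(OCc4ccccc4)c(OCc4ccccc4)c5)[C@H](OCc4ccccc4)C3)[C@@H](OCc4ccccc4)[C@@H](c5ccc(OCc4ccccc4)c(OCc4ccccc4)c5)O2
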